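You asked for a quick number and your hunch was that a slow addition would cost no bis adduct, but slow means nothing without a clock, so I looked for one in the runs. I took it that reagent turns starting material into single product and that a second reagent turns single product into bis adduct, so the two must meet.

| flask | starting material | reagent | remark | time |
|---|---|---|---|---|
| birch | 0.050 M | 1.1 equiv | run made earlier |  |
| ash | 0.025 M | 1.1 equiv | run made earlier |  |
| oak | 0.10 M | 1.1 equiv | run made earlier |  |
| alder | 0.050 M | 2.2 equiv | run made earlier |  |
| Monday's | 0.050 M (fed, over 30 min) | 1.10 equiv | all else is in the flask from the start; the feed brings no volume worth counting | 2.5 h |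
| Saturday's | 0.050 M | 1.10 equiv (fed, over 30 min) | all else is in the flask from the start; the feed brings no volume worth counting | 2.5 h |
| Tuesday's | 0.050 M | 1.10 equiv | everything together at the start | 2.5 h |
| Sunday's | 0.050 M | 1.10 equiv (in portions, 3, over 30 min) | first portion at the start, last at 30 min | 2.5 h |

birch run (percent of the starting material charged)

| time / min | bis adduct / % | single product / % |
|---|---|---|
| 8.00 | 20.7 | 20.6 |
| 12.0 | 21.8 | 15.8 |
| 15.0 | 22.1 | 13.0 |
| 25.0 | 22.8 | 8.0 |
| 40.0 | 23.6 | 4.1 |
| 60.0 | 23.7 | 3.7 |
| 90.0 | 24.9 | 2.9 |

ash run (percent of the starting material charged)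

| time / h | bis adduct / % | single product / % |
|---|---|---|
| 0.133 | 12.6 | 21.7 |
| 0.417 | 16.0 | 9.1 |
| 0.667 | 16.5 | 5.6 |
| 1.00 | 17.0 | 4.7 |
| 1.50 | 17.9 | 4.3 |
| 2.00 | 18.5 | 4.3 |
| 2.50 | 18.4 | 4.1 |

oak run (percent of the starting material charged)

| time / h | bis adduct / % | single product / % |
|---|---|---|
| 0.133 | 28.1 | 18.2 |
| 0.417 | 29.1 | 5.3 |
| 0.667 | 30.2 | 3.5 |
| 1.00 | 29.6 | 2.1 |
| 1.50 | 30.3 | 2.0 |
| 2.00 | 30.5 | 2.0 |
| 2.50 | 29.8 | 2.3 |

alder run (percent of the starting material charged)

| time / h | bis adduct / % | single product / % |
|---|---|---|
| 0.500 | 63.4 | 3.8 |
| 1.00 | 66.0 | 2.5 |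
| 1.50 | 67.3 | 1.3 |
| 2.00 | 68.8 | 0.4 |
| 2.50 | 69.8 | 1.3 |

(readings scatter by 0.3 percentage points)



- the flask that comes out highest in amount of bis adduct, in percent of the starting material charged; "all alike" if 1.5 percentage points covers them all (Monday's / Saturday's / Tuesday's / Sunday's / all alike)
- amount of bis adduct at the end, in percent of the starting material charged, Monday's
- amount of bis adduct at the end, in percent of the starting material charged, Saturday's
- amount of bis adduct at the end, in percent of the starting material charged, Tuesday's
- amount of bis adduct at the end, in percent of the starting material charged, Sunday's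

In birch, the fraction m of the charge standing as single product fell from 20.6% to 8.0% while bis adduct rose from 20.7% to 22.8%, so most of it drained elsewhere. I wrote the loss as a first-order relaxation towards a plateau p, taken as the last reading, 2.9%. Integrated, m − p falls as exp(−t/τ), which gave a drain time of 13.7 min; ash gave 13.5 min.

The feed of 30 min is longer than that, with x, feed time over drain time, at 2.20. Integrating the exponential over a steady feed gives one minus exp(−x), divided by x, as the mean share still undrained when the feed ends: 40.4%. Sunday's portions stood 15.0 min apart, also longer than the drain time. That clock does not rank the flasks, so my naming Tuesday's as highest was a judgement and not a result of the reckoning; Tuesday's has birch's charges run on, so I told you to expect a little above birch's last 24.9%. I put no yields on the other flasks, because that share is a clock and not a yield.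

The forecast also chose Tuesday's, at 25.3%, with Saturday's at 16%, Sunday's at 17% and Monday's at 5% (range 1.5% to 11%), on the ground that “reagent dies before most starting material arrives”.

Tuesday's came out highest at 25.7%, with Saturday's at 20.3%, Sunday's at 19.4% and Monday's at 19.5%, which is 15 percentage points above the forecast.

    starting material + reagent → single product (k = 7.40 /M/min)
    reagent + single product → bis adduct (k = 8.20 /M/min)
    single product ⇌ isomer of the product (K = 14.0, k = 0.0670 /min)
    reagent ⇌ dormant form (K = 5.50, k = 0.120 /min)
    starting material + single product → side product (k = 0.940 /M/min)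

At the end of Monday's feed, free reagent stood at 3.39% of its charge, while the dormant form held 51.6% of that charge. Saturday's, with x at 2.20, ended at 20.3%, while the same flask dosed over 3.00 min, with x at 0.219, ended at 25.4%.

All runs come from a simulation with made-up constants; noise was put on by code.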